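**Calycopterin (17) by carbonylative annulation of a symmetrical iodoresorcinol: synthesis design**

## The problem

Calycopterin (17) is a flavone: benzene ring A is fused to the 4-pyranone ring C, and the 4-hydroxyphenyl ring B sits on C2. It has no stereocentre, so the task is one of constitution and of telling six oxygen functions apart.

- **Oxygen pattern.** Four oxygens are methyl ethers (C3, C6, C7, C8) and two are free phenols (C5, C4').
- **Ring A.** It has no C–H left (C5 to C8 carry oxygen, C4a and C8a are fusion atoms). Its substitution pattern must therefore be complete before ring C is closed, and late electrophilic chemistry on ring A is not available.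
- **Sensitive groups.** The pentaoxygenated ring A is easily oxidised towards quinones. The pyranone opens at C2 under hard nucleophiles or hot alkali. The methyl ethers next to the carbonyl (C3, and C5 if it were methylated) are cleaved by chelating Lewis acids, so a methyl ether is a poor mask for the 5-hydroxyl.
- **C3 methoxyl.** It sits on the carbon that most ring C constructions deliver as C–H, so it has to be carried in or added afterwards.
- **Enabling feature.** C4 is a single carbonyl carbon between C4a and C3 and can come from carbon monoxide. C4a lies between C5 and C8a, both oxygen-bearing. A ring A piece with iodine at the future C4a and free hydroxyls on both neighbours is symmetrical: whichever hydroxyl closes ring C becomes O1, and the other is the 5-OH. C3, C2 and ring B are then an arylacetylene.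

## Retrosynthesis

**17 from 16.** The two phenols of 17 are unmasked last by cutting two benzylic C–O bonds of the bis(benzyl) ether 16. Benzyl is chosen for both positions because it survives amine, CO, palladium, lithium amide and peroxide, and both groups leave in one neutral hydrogenolysis that touches neither the methyl ethers nor the pyranone.

**16 from 15 from 12.** The C3–OMe bond is cut to the flavonol 15, and the C3–O bond of 15 is cut to the C3–H of flavone 12. The alkyne terminus that becomes C3 cannot carry oxygen through the annulation, so oxygenation after ring closure is the price of the key disconnection. C3–H of a flavone is the one position that a hindered lithium amide metalates cleanly, and the boron–oxygen exchange puts the hydroxyl exactly there. With the 5-oxygen benzylated, 15 has a single free hydroxyl and the methylation needs no selectivity.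

**12 from 11.** The 5-O-benzyl bond is cut to the free 5-hydroxyflavone 11. Lithiating 11 directly as its phenoxide would save this step, but the chelated phenoxide consumes base and lowers the acidity of C3–H. One protection step is accepted to make the lithiation dependable.

**11 from 5, 7 and 8 (key disconnection).** Three bonds of ring C are cut at once: C4a–C4, C4–C3 and O1–C2. This leads to the iodoresorcinol 5, the arylacetylene 7 and carbon monoxide 8.
- Against a Baker–Venkataraman or chalcone route, this cut needs no ring A acetophenone and builds the pyranone from three simple pieces in one catalytic operation.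
- Against a mono-protected iodophenol, the symmetrical diol 5 needs no desymmetrisation and delivers the free 5-OH directly.
- The forward reaction must take up CO before the alkyne couples, and must close the six-membered ring, not the five-membered one.

**5 from 4 from 3 from 2 from 1.** The C–I bond of 5 is cut to resorcinol 4, whose only ring C–H is the one flanked by both hydroxyls. The two C–OH bonds of 4 are traced through the bis(boronate) 3 to the dibromide 2. The C–Br bonds of 2 are traced to 1,2,3-trimethoxybenzene 1, whose two outer methoxyls direct electrophiles to C4 and C6. This places the two new oxygens meta to each other with the remaining C–H between them, which direct electrophilic oxygenation of a trimethoxyphenol would not do.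

**7 from 6.** The alkyne carbon–carbon bond of 7 is cut to the commercial aldehyde 6 by a one-carbon homologation. This is one step shorter than a Sonogashira coupling and desilylation from the aryl iodide.

## Roads not taken

**Alternative 1:** The cut is the C2=C3 double bond. The forward key step would convert the keto ylide A2 (2-[2-methoxy-2-(triphenylphosphoranylidene)acetyl]-4,5,6-trimethoxy-1,3-phenylene bis[4-(benzyloxy)benzoate]) into the flavone ester A1 (4'-benzyloxy-5-[4-(benzyloxy)benzoyloxy]-3,6,7,8-tetramethoxyflavone). The ylide carbon attacks one of the two equivalent ortho aroyl ester carbonyls, and the oxaphosphetane collapses with phosphorus leaving as its oxide.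
- Merits: the 3-methoxyl is in place before ring closure, so the C3 oxygenation steps of the chosen plan disappear. The closure is thermal and neutral. The same ring A symmetry is used.
- Weak points: olefination of an ester carbonyl by a stabilised ylide is reluctant, and it is established only for ylides with a hydrogen on the ylide carbon. Here the ylide carbon is fully substituted, the oxaphosphetane is crowded and the alkene formed is tetrasubstituted. A2 is a hexasubstituted aryl ketone flanked by two esters; its assembly needs a ring A carboxylic acid derivative and a methoxy-substituted ylide, and acyl transfer from oxygen to the ylide carbon is a competing path. One equivalent of the ring B acid is spent on the 5-ester.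
- Comparison: Alternative 1 is better in that C3 needs no later work and no strong base is used. The chosen plan sets against it a ring closure with direct precedent on ortho-iodophenols and building blocks that are each four steps or fewer from commercial material.

**Alternative 2:** The cut is the aryl ether bond O1–C8a. The forward key step would oxidise the diketone A4 (4-[2-methoxy-3-oxo-3-(2,3,4,5-tetramethoxyphenyl)propanoyl]phenyl pivalate) at an anode. The enol oxygen attacks the ring A radical cation at its one free carbon, and loss of two electrons and two protons gives A3 (3,5,6,7,8-pentamethoxy-4'-pivaloyloxyflavone).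
- Merits: no halogen and no transition metal are needed. The 3-methoxyl is carried in from the start. Ring A has only one C–H, so the site of closure is not in doubt. On paper it is the shortest route.
- Weak points: the radical cation of a tetramethoxyarene is also open to attack at methoxy-bearing carbons by adventitious nucleophiles, which leads to oxidative demethylation. A3 is electron-rich and may be oxidised further. A 2-substituted 1,3-diketone is poorly enolised, so the oxygen nucleophile is scarce. After closure the 5-methyl ether must be cleaved by a chelating Lewis acid in the presence of the 3-methoxyl, which can chelate as well, and the pivalate must be removed. This closure has no precedent in the flavone series.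
- Comparison: Alternative 2 is as good or better in step count and atom economy if the closure works. The chosen plan sets against it a known catalytic ring closure and a 5-hydroxyl that never has to be freed from a methyl ether.

**Alternative 3:** The cuts are C4–C4a and O1–C2, using the same resorcinol 4. The forward key step would heat 4 with the ketoester A6 (ethyl 3-[4-(benzyloxy)phenyl]-2-methoxy-3-oxopropanoate, racemic) without catalyst. C-Acylation at the free ring carbon through the acylketene (or the ester) and cyclodehydration onto the ketone would give A5 (4'-O-benzylcalycopterin), one hydrogenolysis from 17.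
- Merits: it is clearly the shortest route, about seven steps against ten. It needs no iodination, no CO and no C3 oxygenation, and the 3-methoxyl and 5-OH arrive in place.
- Weak points: uncatalysed condensations of this kind need temperatures near 250 °C, which is harsh for a benzyl ether and a pentaoxygenated phenol. The constitution is not fixed by construction, because Pechmann-type attack of the ring carbon on the ketone would lead to the isomeric coumarin skeleton. The alpha-methoxyl slows acylketene formation and crowds the C-acylation at a carbon already flanked by two hydroxyls.
- Comparison: Alternative 3 wins on step economy. The chosen plan sets against it a constitution that cannot go wrong (the carbonyl carbon is delivered to the carbon that bore iodine, and C2 comes from the alkyne), a reaction temperature roughly half as high, and catalyst control. It pays with three extra steps for the C3 methoxyl and one for the iodide.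

Key step: step 6

## Route

Remark: the transient species 9, 10, 13 and 14 are drawn as simple monomers, and enaminone 10 is drawn as the E isomer; either geometry leads to the same ring closure.

Step 1
Reactants: 1 1,2,3-trimethoxybenzene
Product: 2 1,5-dibromo-2,3,4-trimethoxybenzene
Conditions: NBS (2.2 equiv), MeCN, 0 °C to rt
Reagents that add atoms: N-bromosuccinimide, O=C1CCC(=O)N1Br
Why: Electrophilic aromatic bromination; the first bromine enters para to an outer methoxyl and the second goes to the carbon ortho and para to the two outer methoxyls, whereas the remaining carbon is para only to the twisted, weakly donating central methoxyl.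

Step 2
Reactants: 2 1,5-dibromo-2,3,4-trimethoxybenzene
Product: 3 2,2'-(4,5,6-trimethoxy-1,3-phenylene)bis(4,4,5,5-tetramethyl-1,3,2-dioxaborolane)
Conditions: B2pin2 (2.6 equiv), PdCl2(dppf) (5 mol %), KOAc (6 equiv), 1,4-dioxane, 90 °C
Reagents that add atoms: bis(pinacolato)diboron, CC1(C)OB(OC1(C)C)B1OC(C)(C)C(C)(C)O1
Why: Twofold Miyaura borylation; each C–Br bond undergoes oxidative addition to zerovalent palladium, acetate-assisted transmetalation with the diboron reagent and reductive elimination, and the weak acetate base does not trigger Suzuki coupling of the product.

Step 3
Reactants: 3 2,2'-(4,5,6-trimethoxy-1,3-phenylene)bis(4,4,5,5-tetramethyl-1,3,2-dioxaborolane)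
Product: 4 4,5,6-trimethoxybenzene-1,3-diol
Conditions: 30% aq H2O2, NaOH, THF/H2O, 0 °C, argon; then Na2S2O3, dilute HCl
Reagents that add atoms: hydrogen peroxide, OO
Why: Oxidation of arylboronic esters by alkaline hydroperoxide; hydroperoxide adds to boron, the aryl group migrates from boron to oxygen and the borate is hydrolysed, so each C–B bond becomes C–OH at the same carbon.

Step 4
Reactants: 4 4,5,6-trimethoxybenzene-1,3-diol
Product: 5 2-iodo-4,5,6-trimethoxybenzene-1,3-diol
Conditions: I2 (1.05 equiv), NaHCO3, THF/H2O, 0 °C, dark
Reagents that add atoms: iodine, II
Why: Electrophilic iodination of a phenol under the bicarbonate conditions used for resorcinol itself; the only ring C–H is ortho to both hydroxyls and para to the central methoxyl, so substitution is fast and has no other site, and the buffer prevents acid-promoted deiodination.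

Step 5
Reactants: 6 4-(benzyloxy)benzaldehyde
Product: 7 1-(benzyloxy)-4-ethynylbenzene
Conditions: dimethyl (1-diazo-2-oxopropyl)phosphonate (1.3 equiv), K2CO3 (2 equiv), MeOH, rt
Reagents that add atoms: dimethyl (1-diazo-2-oxopropyl)phosphonate, CC(=O)C(=[N+]=[N-])P(=O)(OC)OC
Why: Seyferth–Gilbert homologation in the Ohira–Bestmann variant; methanolysis frees the diazomethylphosphonate anion, which olefinates the aldehyde, and the diazoalkene loses nitrogen with a 1,2-shift to the terminal alkyne, while the benzyl ether is inert to carbonate in methanol.

Step 6
Reactants: 5 2-iodo-4,5,6-trimethoxybenzene-1,3-diol; 7 1-(benzyloxy)-4-ethynylbenzene; 8 carbon monoxide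
Product: 11 4'-benzyloxy-5-hydroxy-6,7,8-trimethoxyflavone, via ortho-hydroxyaryl ynone 9 (not isolated), via beta-diethylamino enone 10 (not isolated)
Conditions: PdCl2(PPh3)2 (5 mol %), CO (20 bar), 7 (1.5 equiv), Et2NH, 120 °C, autoclave
Reagents that add atoms: diethylamine, CCNCC (only in intermediate 10; lost again on ring closure)
Why: PdCl2(PPh3)2 is reduced by the amine to zerovalent palladium, which inserts into the C–I bond of 5; CO insertion gives an aroylpalladium iodide, the amine-deprotonated alkyne 7 is transferred to palladium, and reductive elimination releases ynone 9 (C4a–C4 and C4–C3). Diethylamine then adds to 9 in conjugate fashion to give enaminone 10, and one flanking phenol attacks the amine-bearing carbon and expels the amine, forming O1–C2 of 11. The closest known reaction type is the palladium-catalysed carbonylative coupling of ortho-iodophenols with terminal alkynes in a secondary amine, which gives flavones in one operation. Ring C closes in the six-membered mode, formally 6-endo-dig on the ynone and in practice a 6-endo-trig addition–elimination on 10. No stereocentre is formed. Six- over five-membered closure (flavone over aurone) is secured by the amine, because in 10 the carbon next to the carbonyl is electron-rich and only the future C2 can accept the phenol. Carbonylative over direct coupling is secured by CO pressure and the absence of copper, and aminolysis of the aroylpalladium by the solvent is held back by the excess of alkyne. The two hydroxyls that flank iodine in 5 are symmetry-equivalent, so either closure gives the same flavone and the other hydroxyl becomes the chelated 5-OH.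

Step 7
Reactants: 11 4'-benzyloxy-5-hydroxy-6,7,8-trimethoxyflavone
Product: 12 4',5-bis(benzyloxy)-6,7,8-trimethoxyflavone
Conditions: BnBr (1.5 equiv), K2CO3, KI (cat.), DMF, 70 °C
Reagents that add atoms: benzyl bromide, BrCc1ccccc1
Why: Williamson etherification; the chelated, hindered 5-hydroxyl is the only acidic group in 11 and is alkylated in hot DMF with iodide catalysis, which removes the one proton that would interfere with the lithiation and installs a group that leaves together with the 4'-O-benzyl group.

Step 8
Reactants: 12 4',5-bis(benzyloxy)-6,7,8-trimethoxyflavone
Product: 15 4',5-bis(benzyloxy)-3-hydroxy-6,7,8-trimethoxyflavone, via 3-lithioflavone 13 (not isolated), via flavon-3-ylboronic dimethyl ester 14 (not isolated)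
Conditions: LiN(iPr)2 (2.0 equiv), THF, −78 °C; B(OMe)3 (3 equiv), −78 to 0 °C; AcOH, 30% aq H2O2, 0 °C to rt
Reagents that add atoms: hydrogen peroxide, OO; trimethyl borate, COB(OC)OC (boron and methoxyls of intermediate 14 only); lithium diisopropylamide, [Li]N(C(C)C)C(C)C (lithium of intermediate 13 only)
Why: Directed lithiation of a flavone at C3 followed by borylation and oxidation; C3–H is the most acidic proton of 12 (vinylic, next to the carbonyl, lithium held by the carbonyl oxygen), the hindered amide does not add to C2 at −78 °C, and the boronate is oxidised by peroxide in acetic acid with the oxygen entering at the carbon that carried boron.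

Step 9
Reactants: 15 4',5-bis(benzyloxy)-3-hydroxy-6,7,8-trimethoxyflavone
Product: 16 4',5-bis(benzyloxy)-3,6,7,8-tetramethoxyflavone
Conditions: MeI (3 equiv), K2CO3, acetone, reflux
Reagents that add atoms: iodomethane, CI
Why: Williamson O-methylation of the flavonol hydroxyl; 15 has a single free hydroxyl, so no selectivity is required, and the enolic 3-OH is acidic enough for carbonate.

Step 10
Reactants: 16 4',5-bis(benzyloxy)-3,6,7,8-tetramethoxyflavone
Product: 17 calycopterin (5-hydroxy-2-(4-hydroxyphenyl)-3,6,7,8-tetramethoxy-4H-chromen-4-one)
Conditions: H2 (1 atm), 10% Pd/C (palladium on carbon), EtOAc/MeOH, rt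
Reagents that add atoms: none
Why: Hydrogenolysis of the two aryl benzyl ethers over palladium on carbon; the tetrasubstituted, vinylogous-ester C2=C3 bond of the 3-methoxyflavone and the aryl methyl ethers are not reduced at room temperature and one atmosphere.

## Compound list

1 | 1,2,3-trimethoxybenzene | COc1cccc(OC)c1OC | starting material
2 | 1,5-dibromo-2,3,4-trimethoxybenzene | COc1c(Br)cc(Br)c(OC)c1OC | intermediate
3 | 2,2'-(4,5,6-trimethoxy-1,3-phenylene)bis(4,4,5,5-tetramethyl-1,3,2-dioxaborolane) | COc1c(B2OC(C)(C)C(C)(C)O2)cc(B2OC(C)(C)C(C)(C)O2)c(OC)c1OC | intermediate
4 | 4,5,6-trimethoxybenzene-1,3-diol | COc1c(O)cc(O)c(OC)c1OC | intermediate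
5 | 2-iodo-4,5,6-trimethoxybenzene-1,3-diol | COc1c(O)c(I)c(O)c(OC)c1OC | intermediate
6 | 4-(benzyloxy)benzaldehyde | O=Cc1ccc(OCc2ccccc2)cc1 | starting material
7 | 1-(benzyloxy)-4-ethynylbenzene | C#Cc1ccc(OCc2ccccc2)cc1 | intermediate
8 | carbon monoxide | [C-]#[O+] | starting material
9 | 3-[4-(benzyloxy)phenyl]-1-(2,6-dihydroxy-3,4,5-trimethoxyphenyl)prop-2-yn-1-one | COc1c(O)c(C(=O)C#Cc2ccc(OCc3ccccc3)cc2)c(O)c(OC)c1OC | intermediate (not isolated)
10 | (E)-3-[4-(benzyloxy)phenyl]-3-(diethylamino)-1-(2,6-dihydroxy-3,4,5-trimethoxyphenyl)prop-2-en-1-one | CCN(CC)/C(=C/C(=O)c1c(O)c(OC)c(OC)c(OC)c1O)c1ccc(OCc2ccccc2)cc1 | intermediate (not isolated)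
11 | 4'-benzyloxy-5-hydroxy-6,7,8-trimethoxyflavone (2-[4-(benzyloxy)phenyl]-5-hydroxy-6,7,8-trimethoxy-4H-chromen-4-one) | COc1c(OC)c(O)c2c(=O)cc(-c3ccc(OCc4ccccc4)cc3)oc2c1OC | intermediate
12 | 4',5-bis(benzyloxy)-6,7,8-trimethoxyflavone | COc1c(OC)c(OCc3ccccc3)c2c(=O)cc(-c3ccc(OCc4ccccc4)cc3)oc2c1OC | intermediate
13 | 4',5-bis(benzyloxy)-3-lithio-6,7,8-trimethoxyflavone | COc1c(OC)c(OCc3ccccc3)c2c(=O)c([Li])c(-c3ccc(OCc4ccccc4)cc3)oc2c1OC | intermediate (not isolated)
14 | dimethyl [4',5-bis(benzyloxy)-6,7,8-trimethoxyflavon-3-yl]boronate | COc1c(OC)c(OCc3ccccc3)c2c(=O)c(B(OC)OC)c(-c3ccc(OCc4ccccc4)cc3)oc2c1OC | intermediate (not isolated)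
15 | 4',5-bis(benzyloxy)-3-hydroxy-6,7,8-trimethoxyflavone | COc1c(OC)c(OCc3ccccc3)c2c(=O)c(O)c(-c3ccc(OCc4ccccc4)cc3)oc2c1OC | intermediate
16 | 4',5-bis(benzyloxy)-3,6,7,8-tetramethoxyflavone | COc1c(OC)c(OCc3ccccc3)c2c(=O)c(OC)c(-c3ccc(OCc4ccccc4)cc3)oc2c1OC | intermediate
17 | calycopterin (4',5-dihydroxy-3,6,7,8-tetramethoxyflavone) | COc1c(OC)c(O)c2c(=O)c(OC)c(-c3ccc(O)cc3)oc2c1OC | target

## Step count and risk

Total steps: 10. Longest linear sequence: 9 steps (steps 1 to 4 and 6 to 10, from 1); step 5 is a one-step branch from 6.

**Step 6 (key step).** What may go wrong:
- aminolysis of the aroylpalladium intermediate by the solvent amine;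
- coupling without CO uptake, followed by five-membered closure onto the alkyne;
- slow oxidative addition into the electron-rich C–I bond that is flanked by two oxygens;
- reductive loss of iodine.

Fallback (no palladium and no CO): it sets out from 4 and returns at 11. Friedel–Crafts acetylation of 4 at its only free carbon (AcOH, BF3·OEt2, 80 °C) gives 1-(2,6-dihydroxy-3,4,5-trimethoxyphenyl)ethan-1-one F1. Deprotonation of both phenols and the methyl ketone with LiN(SiMe3)2 (4 equiv, THF, −78 °C) and C-aroylation of the enolate with 4-(benzyloxy)benzoyl chloride gives 1-[4-(benzyloxy)phenyl]-3-(2,6-dihydroxy-3,4,5-trimethoxyphenyl)propane-1,3-dione F2. Cyclodehydration of F2 in acetic acid with a trace of H2SO4 gives 11, again with either hydroxyl closing to the same product.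

**Step 8.** What may go wrong:
- incomplete deprotonation at C3;
- competing benzylic metalation of the 5-O-benzyl group with Wittig rearrangement;
- attack of the amide at C2 with opening of the pyranone;
- protodeboronation before the oxidation.

Fallback (oxygen-transfer chemistry in place of carbanion chemistry): it sets out from 12 and returns at 15. Epoxidation of the C2=C3 bond with dimethyldioxirane (acetone/CH2Cl2, 0 °C) gives racemic 4',5-bis(benzyloxy)-2,3-epoxy-6,7,8-trimethoxyflavanone F3 (cis-fused oxirane across C2–C3). A catalytic amount of TsOH in CH2Cl2 opens the epoxide at C2 and, after loss of the C3 proton, gives the flavonol 15.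

**Step 2 (with step 3).** What may go wrong:
- hydrodebromination;
- stalling after the first borylation on an electron-rich dibromide with ortho methoxyls, leaving mixtures.

Fallback (sequential halogen–lithium exchange in place of palladium catalysis): it sets out from 2 and returns at 4. One equivalent of nBuLi (THF, −78 °C) exchanges a single bromine, since a second exchange on the aryllithium is disfavoured. Trapping with B(OMe)3 and oxidation with H2O2/AcOH gives 5-bromo-2,3,4-trimethoxyphenol F4. A second exchange on F4 with nBuLi (2.2 equiv, the first equivalent forming the phenoxide), borate trapping and oxidation give 4.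

**Step 4.** What may go wrong:
- oxidation of the very electron-rich ring by the iodinating agent in place of substitution;
- loss of iodine from the product during an acidic isolation.

Fallback (directed metalation in place of electrophilic substitution): it sets out from 4 and returns at 5. Protection of 4 with MOMCl and iPr2NEt gives 1,5-bis(methoxymethoxy)-2,3,4-trimethoxybenzene F5. Lithiation with nBuLi (THF, 0 °C) at the carbon between the two directing acetal groups and quenching with I2 give 2-iodo-1,3-bis(methoxymethoxy)-4,5,6-trimethoxybenzene F6. Brief treatment of F6 with dilute HCl in methanol at rt removes both acetals and gives 5.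

## Further compounds

F1 | step 6 | 1-(2,6-dihydroxy-3,4,5-trimethoxyphenyl)ethan-1-one | CC(=O)c1c(O)c(OC)c(OC)c(OC)c1O
F2 | step 6 | 1-[4-(benzyloxy)phenyl]-3-(2,6-dihydroxy-3,4,5-trimethoxyphenyl)propane-1,3-dione | COc1c(O)c(C(=O)CC(=O)c2ccc(OCc3ccccc3)cc2)c(O)c(OC)c1OC
F3 | step 8 | racemic 4',5-bis(benzyloxy)-2,3-epoxy-6,7,8-trimethoxyflavanone, cis-fused oxirane (one enantiomer drawn) | COc1c(OC)c(OCc2ccccc2)c2C(=O)[C@H]3O[C@@]3(c3ccc(OCc4ccccc4)cc3)Oc2c1OC
F4 | step 2 | 5-bromo-2,3,4-trimethoxyphenol | COc1c(O)cc(Br)c(OC)c1OC
F5 | step 4 | 1,5-bis(methoxymethoxy)-2,3,4-trimethoxybenzene | COCOc1cc(OCOC)c(OC)c(OC)c1OC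
F6 | step 4 | 2-iodo-1,3-bis(methoxymethoxy)-4,5,6-trimethoxybenzene | COCOc1c(I)c(OCOC)c(OC)c(OC)c1OC
A1 | alternative 1 | 4'-benzyloxy-5-[4-(benzyloxy)benzoyloxy]-3,6,7,8-tetramethoxyflavone | COc1c(-c2ccc(OCc3ccccc3)cc2)oc2c(OC)c(OC)c(OC)c(OC(=O)c3ccc(OCc4ccccc4)cc3)c2c1=O
A2 | alternative 1 | 2-[2-methoxy-2-(triphenylphosphoranylidene)acetyl]-4,5,6-trimethoxy-1,3-phenylene bis[4-(benzyloxy)benzoate] | COC(C(=O)c1c(OC(=O)c2ccc(OCc3ccccc3)cc2)c(OC)c(OC)c(OC)c1OC(=O)c1ccc(OCc2ccccc2)cc1)=P(c1ccccc1)(c1ccccc1)c1ccccc1
A3 | alternative 2 | 3,5,6,7,8-pentamethoxy-4'-pivaloyloxyflavone | COc1c(-c2ccc(OC(=O)C(C)(C)C)cc2)oc2c(OC)c(OC)c(OC)c(OC)c2c1=O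
A4 | alternative 2 | 4-[2-methoxy-3-oxo-3-(2,3,4,5-tetramethoxyphenyl)propanoyl]phenyl pivalate (racemic) | COC(C(=O)c1cc(OC)c(OC)c(OC)c1OC)C(=O)c1ccc(OC(=O)C(C)(C)C)cc1
A5 | alternative 3 | 4'-O-benzylcalycopterin (4'-benzyloxy-5-hydroxy-3,6,7,8-tetramethoxyflavone) | COc1c(OC)c(O)c2c(=O)c(OC)c(-c3ccc(OCc4ccccc4)cc3)oc2c1OC
A6 | alternative 3 | ethyl 3-[4-(benzyloxy)phenyl]-2-methoxy-3-oxopropanoate (racemic) | CCOC(=O)C(OC)C(=O)c1ccc(OCc2ccccc2)cc1
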